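**Retrosynthetic overview**
1. Key disconnection: the C2(sp2)–C1′(sp3) bond between an intact chromone nucleus and the chain. This avoids the usual acetophenone + acyl donor (Claisen/Baker–Venkataraman) condensation and cyclodehydration.
2. The chain synthon is the heptacosyl radical, made from octacosanoic acid 1 via its redox-active ester 2 (C28 acid gives C27 alkyl by loss of CO2).
3. The core synthon is a C2 chromonyl anion, made from 5,7-dihydroxychromone 3 via bis-MOM ether 4 and direct C2–H zincation (5).
4. Ni-catalysed union of 5 and 2 gives 6 at the chromone oxidation level, and acid removes the MOM groups to give 7.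
5. Ring order: no ring is formed, because the benzene and γ-pyrone rings arrive together in 3.

Assumption: the target SMILES (unbranched C27 chain, C36H60O4) has no stereocentre or stereogenic double bond, so it is achiral and "single enantiomer" calls for no stereocontrol.

**Step 1**
Reactants: 1 octacosanoic acid (montanic acid)
Product: 2 4,5,6,7-tetrachloro-1,3-dioxoisoindolin-2-yl octacosanoate (TCNHPI redox-active ester)
Conditions: TCNHPI (1.05 equiv), DIC (1.1 equiv), DMAP (10 mol%), CH2Cl2/THF 1:1, 40 °C; crystallise on cooling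
Reagents that add atoms: N-hydroxytetrachlorophthalimide (TCNHPI), ON1C(=O)c2c(Cl)c(Cl)c(Cl)c(Cl)c2C1=O
Why: Steglich-type carbodiimide esterification, in which DIC/DMAP turn the acid into an acyl-pyridinium species that the acidic N–OH of TCNHPI intercepts to give a crystalline activated ester; no stereocentre is involved.

**Step 2**
Reactants: 3 5,7-dihydroxy-4H-chromen-4-one (5,7-dihydroxychromone)
Product: 4 5,7-bis(methoxymethoxy)-4H-chromen-4-one
Conditions: NaH (2.6 equiv), MOMCl (2.6 equiv), DMF, 0 °C → rt
Reagents that add atoms: chloromethyl methyl ether (MOMCl), COCCl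
Why: Williamson-type O-alkylation, in which irreversible deprotonation by non-nucleophilic hydride breaks the 5-OH···O=C4 hydrogen bond, so both phenoxides are capped by the hard electrophile without opening the 2-unsubstituted pyrone, and the acidic protons that would quench the zinc amide are removed.

**Step 3**
Reactants: 4 5,7-bis(methoxymethoxy)-4H-chromen-4-one; 2 4,5,6,7-tetrachloro-1,3-dioxoisoindolin-2-yl octacosanoate
Product: 6 2-heptacosyl-5,7-bis(methoxymethoxy)-4H-chromen-4-one, via [5,7-bis(methoxymethoxy)-4-oxo-4H-chromen-2-yl]zinc chloride 5 (not isolated)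
Conditions: 4 (2.2 equiv), TMPZnCl·LiCl (2.0 equiv), THF, 25 °C, 1 h; then 2 (1.0 equiv, added in warm THF), Ni(acac)2 (10 mol%), 2,2′-bipyridine (10 mol%), THF/DMF 3:1, 25 → 40 °C, 12 h; sat. aq NH4Cl
Reagents that add atoms: 2,2,6,6-tetramethylpiperidinylzinc chloride·LiCl, CC1(C)CCCC(C)(C)N1[Zn]Cl.[Li+].[Cl-] (supplies the ZnCl of intermediate 5 only; nothing from it remains in 6)
Why: Proposed new method: each half is a known reaction type but the pairing is untested – the Lewis-acid-free zinc amide removes the most acidic proton, C2–H (sp2, α to the ring oxygen and vinylogously acidified by C4=O), to give α-oxyalkenylzinc 5 without touching the MOM ethers, the arene C–H bonds or the carbonyl; 5 then transmetalates to (bipy)Ni(I), the Ni(I)–chromonyl reduces ester 2 by SET, N–O cleavage and loss of CO2 release the primary heptacosyl radical, Ni(II) captures it, and C(sp2)–C(sp3) reductive elimination from Ni(III) forges C2–C1′ directly at the chromone oxidation level; the closest known reaction type is the Ni-catalysed decarboxylative Negishi alkenylation/arylation of redox-active esters with alkenyl- and (hetero)arylzinc halides, and no stereocentre is created.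

**Step 4**
Reactants: 6 2-heptacosyl-5,7-bis(methoxymethoxy)-4H-chromen-4-one
Product: 7 2-heptacosyl-5,7-dihydroxy-4H-chromen-4-one (target)
Conditions: 6 M aq HCl, THF, 55 °C; precipitate with water, recrystallise (CHCl3/MeOH)
Reagents that add atoms: none
Why: Acid-catalysed acetal hydrolysis (MOM cleavage via the oxocarbenium ion) frees both phenols, while the γ-pyrone and the saturated chain are inert to aqueous acid.

**Compound list**
1 | octacosanoic acid | CCCCCCCCCCCCCCCCCCCCCCCCCCCC(=O)O | starting material
2 | 4,5,6,7-tetrachloro-1,3-dioxoisoindolin-2-yl octacosanoate | CCCCCCCCCCCCCCCCCCCCCCCCCCCC(=O)ON1C(=O)c2c(Cl)c(Cl)c(Cl)c(Cl)c2C1=O | intermediate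
3 | 5,7-dihydroxy-4H-chromen-4-one | O=c1ccoc2cc(O)cc(O)c12 | starting material
4 | 5,7-bis(methoxymethoxy)-4H-chromen-4-one | COCOc1cc(OCOC)c2c(=O)ccoc2c1 | intermediate
5 | [5,7-bis(methoxymethoxy)-4-oxo-4H-chromen-2-yl]zinc chloride (LiCl complex, not isolated) | COCOc1cc(OCOC)c2c(=O)cc([Zn]Cl)oc2c1 | intermediate
6 | 2-heptacosyl-5,7-bis(methoxymethoxy)-4H-chromen-4-one | CCCCCCCCCCCCCCCCCCCCCCCCCCCc1cc(=O)c2c(OCOC)cc(OCOC)cc2o1 | intermediate
7 | 2-heptacosyl-5,7-dihydroxy-4H-chromen-4-one (achiral) | CCCCCCCCCCCCCCCCCCCCCCCCCCCc1cc(=O)c2c(O)cc(O)cc2o1 | target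

**Total step count:** 4. **Longest linear sequence:** 3 (3 → 4 → 6 → 7, or 1 → 2 → 6 → 7).

**Three steps most likely to fail**

**Step 3 (highest risk).**
- The electron-poor α-oxyalkenylzinc may transmetalate slowly.
- The primary radical may leak to heptacosane or heptacosene, or add to surplus 4.
- The waxy ester is poorly soluble.
- Fallback: give up the organometallic union for radical conjugate addition followed by re-oxidation. It sets out from 2 and 4.
- Irradiating 2 with 4 (3 equiv), Ru(bpy)3(PF6)2 (1 mol%) and Hantzsch ester (1.5 equiv) in CH2Cl2 (blue LED, 30 °C) generates the same heptacosyl radical. This radical adds to C2 of the chromone (Giese reaction) to give (±)-2-heptacosyl-5,7-bis(methoxymethoxy)chroman-4-one F1.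
- Dehydrogenation with DDQ in dioxane at 100 °C erases the temporary stereocentre and comes back to the route at 6.

**Step 2.**
- The chelated 5-OH may resist alkylation.
- The 2-unsubstituted pyrone may be opened by traces of hydroxide or by dimethylamine from the DMF.
- Fallback: change the protecting-group strategy and the way it is removed. It sets out from 3.
- BnBr/K2CO3 in DMF at 60 °C gives 5,7-bis(benzyloxy)-4H-chromen-4-one F2.
- TMPZnCl·LiCl converts this into [5,7-bis(benzyloxy)-4-oxo-4H-chromen-2-yl]zinc chloride F3, which is used in situ.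
- Ni-catalysed coupling with 2 gives 5,7-bis(benzyloxy)-2-heptacosyl-4H-chromen-4-one F4.
- Neutral hydrogenolysis (H2, Pd/C, THF/EtOAc, 40 °C) comes back to the route at 7.

**Step 1.**
- The C28 acid is barely soluble.
- N-acylurea formation competes with esterification.
- The tetrachloro ester hydrolyses easily on silica.
- Fallback: replace the redox-active ester with an alkyl halide electrophile. It sets out from 1.
- Hunsdiecker–Suárez decarboxylative iodination (PhI(OAc)2, I2, chlorobenzene, visible light, 80 °C) gives 1-iodoheptacosane F5.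
- F5 is joined to zinc reagent 5 (made from 4 as in step 3) by a Pd-catalysed alkyl Negishi coupling (Pd2(dba)3, PCyp3, N-methylimidazole, THF/NMP, 80 °C). This comes back to the route at 6.

**Further compounds**
F1 | step 3 | (±)-2-heptacosyl-5,7-bis(methoxymethoxy)chroman-4-one (racemic) | CCCCCCCCCCCCCCCCCCCCCCCCCCCC1CC(=O)c2c(OCOC)cc(OCOC)cc2O1
F2 | step 2 | 5,7-bis(benzyloxy)-4H-chromen-4-one | O=c1ccoc2cc(OCc3ccccc3)cc(OCc3ccccc3)c12
F3 | step 2 | [5,7-bis(benzyloxy)-4-oxo-4H-chromen-2-yl]zinc chloride | O=c1cc([Zn]Cl)oc2cc(OCc3ccccc3)cc(OCc3ccccc3)c12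
F4 | step 2 | 5,7-bis(benzyloxy)-2-heptacosyl-4H-chromen-4-one | CCCCCCCCCCCCCCCCCCCCCCCCCCCc1cc(=O)c2c(OCc3ccccc3)cc(OCc3ccccc3)cc2o1
F5 | step 1 | 1-iodoheptacosane | CCCCCCCCCCCCCCCCCCCCCCCCCCCI
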